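## The problem

The target is a stilbene trimer: nine phenols on five benzene rings around a compact pentacyclic core. At its centre is ring C, a resorcinol with a single hydrogen. Going round it, c1 carries the oxygen of dihydrofuran D1, c2 the hydrogen, c3 the oxygen of dihydrofuran D2, c4 the carbon C-d, c5 a CH2 group and c6 the carbon C-b. C-b, the CH2 group and C-c (the CH bearing a 2,4-dihydroxyphenyl group) close the seven-membered carbocycle, ring S, between ring C and the second resorcinol, ring B. Ring D1 (O–C-a–C-b, 4-hydroxyphenyl on C-a) and ring D2 (O–C-e–C-d, 2,4-dihydroxyphenyl on C-e, 3,5-dihydroxyphenyl on C-d) are both trans. Of the five stereocentres (C-a R, C-b R, C-c R, C-d S, C-e S), C-c and C-b are 1,4-related across one edge of ring B inside ring S, so one can direct the other, and C-a follows C-b through the trans dihydrofuran. The pair C-d/C-e is insulated from them by the flat ring C and needs reagent control, with C-e then following C-d. The benzylic C–O bonds of the dihydrofurans (above all C-e–O, next to an ortho/para-dioxygenated ring) ionise under acid, the free polyphenol is air-sensitive, and C-c is at risk under base whenever unsaturation is conjugated to its hydrogen. The enabling feature is ring C itself: with C-b as a ketone it is a 2,4-dihydroxyaryl ketone whose c5–c6 bond is also a bond of ring S. That is the retron of a Michael–Claisen condensation between a β-keto ester (c6, C-b, c1) and an ynone (c5, c4, c3, c2) tethered through C-c and ring B, so one C–C bond closes both rings.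

## Retrosynthesis

Target 32 is traced to its nona-O-methyl ether 31 by cleavage of nine O–CH3 bonds. Methyl ethers are the only masks that survive every base, hydride and organometallic used earlier; benzyl ethers would need hydrogenolysis next to two benzylic C–O bonds. The forward step asks for ether cleavage cold enough to keep the dihydrofurans closed.

Ring D2 of 31 is cut at C-d–C-e and C-e–O, giving the o-quinone methide 30 and a benzylic sulfonium ylide. This removes two stereocentres and one aryl ring in one step and leaves ring C with a one-carbon handle on c4. The o-quinone methide comes from sulfone 26, this from carbinol 25, and 25 from salicylaldehyde 23 and the aryl Grignard reagent 24. Aldehyde 23 comes from phenol 22 by ortho-formylation. The ylide comes from salt 29 (from alcohol 27 and the chiral sulfide 28). The forward reaction must set C-e by the sulfide, close trans, and formylate c4 and not c2.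

Ring D1 of 22 is cut the same way, at C-a–C-b and C-a–O, back to o-quinone methide 20 and the ylide of salt 19 (from alcohol 18). Here the methide carbon C-b lies in ring S, so the existing centre C-c can direct the attack, which an acid-mediated closure under equilibrium would not guarantee. Allyl ether 21 is the direct product. Its precursor chain is sulfone 17, carbinol 16, ketone 15 and the free resorcinol 14, whose hydrogen-bonded and free phenols are told apart by allylation.

Dibenzosuberone 14 is cut at two ring C bonds: c5–c6, which is shared with ring S, and c1–c2. This gives the open-chain precursor 12, in which a β-keto ester on ring B and a methyl ynone are joined through C-c. Against a Friedel–Crafts closure of ring S onto a preformed resorcinol, this cut builds the resorcinol and the seven-membered ring together and delivers the two phenols already differentiated. The precursor has one stereocentre and no ring beyond the two arenes. The forward cascade must add at the alkyne before the base can isomerise it, and close by C-acylation. It passes through adduct 13.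

Ynone 12 is traced to alkyne 11 (C–C bond between the alkyne terminus and the acetyl carbon, acetylide plus Weinreb amide), and 11 to ester 10 (bond between the aryl carbonyl and the α-carbon, crossed Claisen). The order matters: the β-keto ester must exist before the ynone, and the ynone must be released only on acidic quench.

Alkyne 10 comes from phenol 9 by methylation, and 9 from lactol 8 by one-carbon homologation. The lactol comes from lactone 7. The lactone carbonyl carbon thus becomes the internal alkyne carbon (the later c5).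

Lactone 7 is cut at the C-c–aryl bond to coumarin 5 and boronic acid 6. The coumarin holds the acceptor planar, so the ring B ester next to C4 does not block either face. It also ties one of the two 2,4-dioxygenated rings into a lactone, which makes C-c a stereocentre that a catalyst can set. A Friedel–Crafts benzylation of the benzoate would be shorter but racemic and would compete with self-alkylation of the more electron-rich carbinol.

Coumarin 5 comes from salicylaldehyde 3 via cinnamate 4, 3 from aldehyde 2 by chelation-directed demethylation, and 2 from methyl 3,5-dimethoxybenzoate 1 by formylation.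

## Roads not taken

Alternative 1: Ring S is cut at the C-c=CH double bond of dibenzosuberene A1, which would come from intramolecular McMurry coupling of keto aldehyde A2 (ring C aldehyde and ring B diaryl ketone held together by C-b of a preformed ring D1).
- Merits: ring D1 and its two centres are made on a small benzofuran where the trans outcome can be checked early, and reductive carbonyl coupling to dibenzosuberenes has direct precedent.
- Weak points: C-c is sp2 in A1 and must be created afterwards by hydrogenating a hindered triaryl-substituted ring alkene, with C-b as the only control element and with a benzyl ether and a benzylic C–O bond exposed to the catalyst. The diaryl ketone of A2 is flanked by two ortho substituents, so arrest at the pinacol stage is likely. Ring C must be bought or made separately, and ring D2 is still to come.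
- Comparison: A1 is more convergent for rings D1 and S. The chosen plan sets C-c first by catalysis, never has to reduce that alkene, and uses C-c to direct C-b.

Alternative 2: Ring D2 is cut at C-d–aryl, C-d–C-e and C-e–O and built first, by adding Grignard reagent 24 to the O-Boc salicylaldehyde A4 and trapping the resulting o-quinone methide with the chiral ylide of salt 29 to give bromide A3.
- Merits: the remote pair C-d/C-e is set by a reagent on a small achiral substrate, where purity can be upgraded. On this point it is better than the chosen route, which runs the same kind of annulation at the penultimate step.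
- Weak points: everything else (ring S, ring D1, C-c, ring B) must then be built around a pentasubstituted arene from one bromide and one C–H bond. The most acid-labile unit of the molecule, C-e–O, has to survive all of it. The three-component coupling combines a Grignard reagent and a semi-stabilised ylide in one flask.
- Comparison: the chosen plan answers with one cascade for rings C and S and with a ring D2 that meets only the final deprotection.

Alternative 3: Ring B is cut into a vinylketene and ethoxyacetylene. Photolysis of diazo ketone A6 and Danheiser benzannulation would give phenol A5 with four new C–C bonds.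
- Merits: more bonds per step than the chosen key step, a late convergent ring construction, and ring B oxygens differentiated.
- Weak points: A6 must already hold ring C, both dihydrofurans and all five stereocentres. It is then exposed to ultraviolet light and to the heat of the cyclobutenone opening. C-c sits allylic and γ to the ketene, where it can epimerise. A6 is also much harder to make than 12.
- Comparison: A5 is reached in a more striking step, but the chosen plan places its key step where only one stereocentre and no dihydrofuran can be lost.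

Key step: step 10

Assumption: (R)-SEGPHOS is taken to deliver the aryl group to the face that gives (4R)-7, by analogy with the arylation of simple coumarins; if the sense is opposite, the (S)-ligand is used.
Assumption: the (1R,4R,5R) sulfide 28, alkylated on the sulfur lone pair that faces the one-carbon bridge, is taken to give the (S)-configured C-e; if the sense is opposite, the enantiomeric sulfide is used.
Assumption: the Grignard solution 24 and both enantiomers of sulfide 28 are taken as purchasable.

Step 1
Reactants: 1 methyl 3,5-dimethoxybenzoate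
Product: 2 methyl 2-formyl-3,5-dimethoxybenzoate
Conditions: Cl2CHOMe, TiCl4, CH2Cl2, −10 °C → rt; H2O
Reagents that add atoms: dichloromethyl methyl ether, COC(Cl)Cl; water, O
Why: Rieche formylation (electrophilic aromatic substitution by the TiCl4-activated chloromethyl oxocarbenium ion); C2 is para to one methoxy group and ortho to the other and is less crowded than C4 between the two methoxy groups.

Step 2
Reactants: 2 methyl 2-formyl-3,5-dimethoxybenzoate
Product: 3 methyl 2-formyl-3-hydroxy-5-methoxybenzoate
Conditions: BCl3, CH2Cl2, −78 → 0 °C; H2O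
Reagents that add atoms: none
Why: Chelation-directed Lewis-acid ether cleavage: BCl3 bridges the formyl oxygen and the ortho methoxy oxygen, so chloride removes only that methyl group; the 5-methoxy group and the ester cannot form such a chelate.

Step 3
Reactants: 3 methyl 2-formyl-3-hydroxy-5-methoxybenzoate
Product: 5 methyl 7-methoxy-2-oxo-2H-chromene-5-carboxylate, via ethyl (E)-cinnamate 4 (not isolated)
Conditions: Ph3P=CHCO2Et, PhNEt2, 200 °C
Reagents that add atoms: ethyl (triphenylphosphoranylidene)acetate, CCOC(=O)C=P(c1ccccc1)(c1ccccc1)c1ccccc1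
Why: Wittig olefination of the salicylaldehyde, then thermal E/Z equilibration and lactonisation of the ortho-hydroxycinnamate, the standard one-flask coumarin synthesis; no stereocentre is formed.

Step 4
Reactants: 5 methyl 7-methoxy-2-oxo-2H-chromene-5-carboxylate; 6 (2,4-dimethoxyphenyl)boronic acid
Product: 7 methyl (4R)-4-(2,4-dimethoxyphenyl)-7-methoxy-2-oxo-3,4-dihydro-2H-chromene-5-carboxylate
Conditions: Rh(acac)(C2H4)2 (3 mol %), (R)-SEGPHOS, 1,4-dioxane/H2O 10:1, 60 °C
Reagents that add atoms: none
Why: Hayashi–Miyaura asymmetric 1,4-addition of an arylboronic acid to a coumarin with a monovalent rhodium–bisphosphine catalyst (insertion of the alkene into aryl–Rh, then protonolysis); the planar lactone keeps both faces of C4 open although C5 carries the ester, the ester makes the acceptor more electrophilic, and the ligand selects the face so that C4, the later C-c, is formed R.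

Step 5
Reactants: 7 methyl (4R)-4-(2,4-dimethoxyphenyl)-7-methoxy-2-oxo-3,4-dihydro-2H-chromene-5-carboxylate
Product: 8 methyl (4R)-4-(2,4-dimethoxyphenyl)-2-hydroxy-7-methoxy-3,4-dihydro-2H-chromene-5-carboxylate (both C2 epimers)
Conditions: iBu2AlH (1.05 equiv), CH2Cl2, −78 °C; aq. potassium sodium tartrate
Reagents that add atoms: none
Why: Partial reduction of a lactone to the lactol; the aryl lactone is far more electrophilic than the conjugated ortho-substituted methyl benzoate, and the aluminium hemiacetal does not collapse at −78 °C.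

Step 6
Reactants: 8 methyl (4R)-4-(2,4-dimethoxyphenyl)-2-hydroxy-7-methoxy-3,4-dihydro-2H-chromene-5-carboxylate
Product: 9 methyl 2-[(1R)-1-(2,4-dimethoxyphenyl)but-3-yn-1-yl]-3-hydroxy-5-methoxybenzoate
Conditions: MeC(O)C(N2)P(O)(OMe)2, K2CO3, MeOH, 0 °C → rt
Reagents that add atoms: dimethyl (1-diazo-2-oxopropyl)phosphonate, CC(=O)C(=[N+]=[N-])P(=O)(OC)OC
Why: Seyferth–Gilbert homologation in the Ohira–Bestmann form, acting on the hydroxy aldehyde tautomer of the lactol; the former lactone carbon becomes the internal alkyne carbon, and the stereocentre is β to the aldehyde and cannot enolise.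

Step 7
Reactants: 9 methyl 2-[(1R)-1-(2,4-dimethoxyphenyl)but-3-yn-1-yl]-3-hydroxy-5-methoxybenzoate
Product: 10 methyl 2-[(1R)-1-(2,4-dimethoxyphenyl)but-3-yn-1-yl]-3,5-dimethoxybenzoate
Conditions: MeI, K2CO3, DMF, rt
Reagents that add atoms: iodomethane, CI
Why: Williamson methylation of the only phenol; this oxygen must be capped because a free phenoxide would add to the ynone (6-exo-dig oxa-Michael) in step 10.

Step 8
Reactants: 10 methyl 2-[(1R)-1-(2,4-dimethoxyphenyl)but-3-yn-1-yl]-3,5-dimethoxybenzoate
Product: 11 methyl 3-{2-[(1R)-1-(2,4-dimethoxyphenyl)but-3-yn-1-yl]-3,5-dimethoxyphenyl}-3-oxopropanoate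
Conditions: MeOAc, LiN(iPr)2, THF, −78 °C; add 10, −78 → −20 °C; aq. NH4Cl
Reagents that add atoms: methyl acetate, CC(=O)OC
Why: Crossed Claisen condensation of a non-enolisable aryl ester with excess lithium enolate of methyl acetate; the β-keto ester is stored in the flask as its enolate, which stops a second addition.

Step 9
Reactants: 11 methyl 3-{2-[(1R)-1-(2,4-dimethoxyphenyl)but-3-yn-1-yl]-3,5-dimethoxyphenyl}-3-oxopropanoate
Product: 12 methyl 3-{2-[(1R)-1-(2,4-dimethoxyphenyl)-5-oxohex-3-yn-1-yl]-3,5-dimethoxyphenyl}-3-oxopropanoate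
Conditions: LiN(iPr)2 (2.2 equiv), THF, −78 °C; MeC(O)N(OMe)Me, −78 → −40 °C; AcOH, −78 °C
Reagents that add atoms: N-methoxy-N-methylacetamide, CC(=O)N(C)OC
Why: Acylation of a lithium acetylide with a Weinreb amide; the first equivalent of base masks the β-keto ester as its unreactive enolate, the second forms the acetylide, and the chelated adduct releases the ynone only on acidic quench, so ynone and β-keto ester never meet base before step 10.

Step 10
Reactants: 12 methyl 3-{2-[(1R)-1-(2,4-dimethoxyphenyl)-5-oxohex-3-yn-1-yl]-3,5-dimethoxyphenyl}-3-oxopropanoate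
Product: 14 (11R)-11-(2,4-dimethoxyphenyl)-6,8-dihydroxy-1,3-dimethoxy-10,11-dihydro-5H-dibenzo[a,d][7]annulen-5-one, via cycloheptenone Michael adduct 13 (not isolated)
Conditions: Cs2CO3 (3 equiv), DMF, 0 °C → rt, then 60 °C; aq. HCl
Reagents that add atoms: none
Why: Cs2CO3 deprotonates only the β-keto ester, and the stabilised carbanion adds to the alkyne carbon β to the ketone of the tethered ynone; this intramolecular Michael addition is 7-exo-dig and closes ring S through the bond that becomes C5a–C9a (c6–c5) of ring C. Adduct 13 is deprotonated again at C6 to a delocalised dienolate in which rotation about the former triple bond is free, so the geometry with the acetyl group cis to the ester is reached. In that geometry the methyl ketone enolate, formed by proton transfer, attacks the ester (Claisen condensation, 6-exo-trig), methoxide leaves, and the cyclohexadienone tautomerises at once to the resorcinol, whose phenoxide is the thermodynamic sink. The closest known reactions are the Michael–Claisen synthesis of cyclohexane-1,3-diones from malonates or β-keto esters and enones, and its ynone version that gives resorcinols directly; here the partners are tethered. No stereocentre is formed; C11 (C-c) is carried through, protected by the mild base and the fast intramolecular addition, which leave no time for isomerisation of the propargylic CH2 to an allenone or dienone. Two selectivities are needed: C-acylation over O-acylation (an α-pyrone formed through the enol oxygen can reopen under the basic conditions, the phenoxide cannot) and Claisen over aldol closure (the aryl ketone already belongs to ring S and its aldol product cannot aromatise, so it reverts). The product has one hydrogen-bonded and one free phenol, which step 11 uses.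

Step 11
Reactants: 14 (11R)-11-(2,4-dimethoxyphenyl)-6,8-dihydroxy-1,3-dimethoxy-10,11-dihydro-5H-dibenzo[a,d][7]annulen-5-one
Product: 15 (11R)-11-(2,4-dimethoxyphenyl)-6-hydroxy-1,3-dimethoxy-8-(prop-2-en-1-yloxy)-10,11-dihydro-5H-dibenzo[a,d][7]annulen-5-one
Conditions: allyl bromide (1.1 equiv), K2CO3, acetone, rt
Reagents that add atoms: allyl bromide, C=CCBr
Why: Williamson etherification; in a 2,4-dihydroxyaryl ketone the 6-hydroxy group is locked in a hydrogen bond to the carbonyl, so carbonate deprotonates and alkylates only the 8-hydroxy group para to the ketone.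

Step 12
Reactants: 15 (11R)-11-(2,4-dimethoxyphenyl)-6-hydroxy-1,3-dimethoxy-8-(prop-2-en-1-yloxy)-10,11-dihydro-5H-dibenzo[a,d][7]annulen-5-one
Product: 16 (11R)-11-(2,4-dimethoxyphenyl)-1,3-dimethoxy-8-(prop-2-en-1-yloxy)-10,11-dihydro-5H-dibenzo[a,d][7]annulene-5,6-diol (both C5 epimers)
Conditions: NaBH4, THF/MeOH, 0 °C
Reagents that add atoms: none
Why: Hydride reduction of the diaryl ketone; the new carbinol centre is irrelevant because C5 becomes sp2 again in step 15, and the low temperature avoids loss of hydroxide and over-reduction.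

Step 13
Reactants: 16 (11R)-11-(2,4-dimethoxyphenyl)-1,3-dimethoxy-8-(prop-2-en-1-yloxy)-10,11-dihydro-5H-dibenzo[a,d][7]annulene-5,6-diol
Product: 17 (11R)-11-(2,4-dimethoxyphenyl)-1,3-dimethoxy-5-(4-methylbenzenesulfonyl)-8-(prop-2-en-1-yloxy)-10,11-dihydro-5H-dibenzo[a,d][7]annulen-6-ol (both C5 epimers)
Conditions: TolSO2Na, HCO2H, CH2Cl2/H2O, rt
Reagents that add atoms: sodium 4-methylbenzenesulfinate, Cc1ccc(S(=O)[O-])cc1.[Na+]
Why: SN1 substitution of the doubly benzylic, ortho-hydroxy-activated carbinol by sulfinate at sulfur under mild acid, the usual way to a bench-stable 2-(sulfonylalkyl)phenol as o-quinone methide precursor.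

Step 14
Reactants: 18 (4-methoxyphenyl)methanol
Product: 19 1-[(4-methoxyphenyl)methyl]thiolan-1-ium tetrafluoroborate
Conditions: tetrahydrothiophene, aq. HBF4, CH2Cl2, 0 °C → rt
Reagents that add atoms: tetrahydrothiophene, C1CCSC1; tetrafluoroboric acid, [H+].F[B-](F)(F)F
Why: Acid-mediated SN1 alkylation of the sulfide by the 4-methoxybenzyl cation; the non-nucleophilic counter-ion gives a crystalline salt.

Step 15
Reactants: 17 (11R)-11-(2,4-dimethoxyphenyl)-1,3-dimethoxy-5-(4-methylbenzenesulfonyl)-8-(prop-2-en-1-yloxy)-10,11-dihydro-5H-dibenzo[a,d][7]annulen-6-ol; 19 1-[(4-methoxyphenyl)methyl]thiolan-1-ium tetrafluoroborate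
Product: 21 (1R,7R,11bR)-7-(2,4-dimethoxyphenyl)-8,10-dimethoxy-1-(4-methoxyphenyl)-4-(prop-2-en-1-yloxy)-1,6,7,11b-tetrahydrobenzo[6,7]cyclohepta[1,2,3-cd][1]benzofuran, via o-quinone methide 20 (not isolated)
Conditions: Cs2CO3, CH2Cl2/MeCN, 0 °C → rt
Reagents that add atoms: none
Why: Formal (4+1) annulation of a sulfonium ylide with an o-quinone methide: the phenoxide of 17 expels sulfinate to give 20, the ylide adds to C5 (C-b) from the face opposite the pseudo-axial 2,4-dimethoxyphenyl group on C11 (C-c), and the phenoxide displaces tetrahydrothiophene at C-a with inversion (5-exo-tet) from the anti betaine, which gives the trans ring D1; C-b is thus set by C-c and C-a by C-b.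

Step 16
Reactants: 21 (1R,7R,11bR)-7-(2,4-dimethoxyphenyl)-8,10-dimethoxy-1-(4-methoxyphenyl)-4-(prop-2-en-1-yloxy)-1,6,7,11b-tetrahydrobenzo[6,7]cyclohepta[1,2,3-cd][1]benzofuran
Product: 22 (1R,7R,11bR)-7-(2,4-dimethoxyphenyl)-8,10-dimethoxy-1-(4-methoxyphenyl)-1,6,7,11b-tetrahydrobenzo[6,7]cyclohepta[1,2,3-cd][1]benzofuran-4-ol
Conditions: Pd(PPh3)4 (5 mol %), morpholine, THF, rt
Reagents that add atoms: none
Why: Tsuji–Trost deallylation with zerovalent palladium (π-allyl complex trapped by morpholine); the neutral conditions leave the benzylic C–O bond of ring D1 alone, which hydrogenolysis of a benzyl ether might not.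

Step 17
Reactants: 22 (1R,7R,11bR)-7-(2,4-dimethoxyphenyl)-8,10-dimethoxy-1-(4-methoxyphenyl)-1,6,7,11b-tetrahydrobenzo[6,7]cyclohepta[1,2,3-cd][1]benzofuran-4-ol
Product: 23 (1R,7R,11bR)-7-(2,4-dimethoxyphenyl)-4-hydroxy-8,10-dimethoxy-1-(4-methoxyphenyl)-1,6,7,11b-tetrahydrobenzo[6,7]cyclohepta[1,2,3-cd][1]benzofuran-5-carbaldehyde
Conditions: MgCl2, Et3N, (CH2O)n, MeCN, reflux; aq. HCl
Reagents that add atoms: paraformaldehyde (as formaldehyde), C=O
Why: Magnesium-mediated ortho-formylation of a phenol (Casnati–Skattebøl): formaldehyde is delivered inside the magnesium phenoxide only to a carbon ortho to the free hydroxy group, so the other electron-rich rings are not touched; of the two ortho carbons, C5 (para to the furan oxygen) is preferred over C3 between the two oxygens, as in the formylation of 6-hydroxy-2,3-dihydrobenzofuran.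

Step 18
Reactants: 23 (1R,7R,11bR)-7-(2,4-dimethoxyphenyl)-4-hydroxy-8,10-dimethoxy-1-(4-methoxyphenyl)-1,6,7,11b-tetrahydrobenzo[6,7]cyclohepta[1,2,3-cd][1]benzofuran-5-carbaldehyde; 24 (3,5-dimethoxyphenyl)magnesium chloride
Product: 25 (1R,7R,11bR)-5-[(3,5-dimethoxyphenyl)(hydroxy)methyl]-7-(2,4-dimethoxyphenyl)-8,10-dimethoxy-1-(4-methoxyphenyl)-1,6,7,11b-tetrahydrobenzo[6,7]cyclohepta[1,2,3-cd][1]benzofuran-4-ol (both carbinol epimers)
Conditions: THF, −78 → 0 °C; aq. NH4Cl
Reagents that add atoms: none
Why: Grignard addition to the aldehyde after the first equivalent has deprotonated the phenol; the carbinol configuration does not matter because this carbon becomes sp2 in step 21.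

Step 19
Reactants: 25 (1R,7R,11bR)-5-[(3,5-dimethoxyphenyl)(hydroxy)methyl]-7-(2,4-dimethoxyphenyl)-8,10-dimethoxy-1-(4-methoxyphenyl)-1,6,7,11b-tetrahydrobenzo[6,7]cyclohepta[1,2,3-cd][1]benzofuran-4-ol
Product: 26 (1R,7R,11bR)-5-[(3,5-dimethoxyphenyl)(4-methylbenzenesulfonyl)methyl]-7-(2,4-dimethoxyphenyl)-8,10-dimethoxy-1-(4-methoxyphenyl)-1,6,7,11b-tetrahydrobenzo[6,7]cyclohepta[1,2,3-cd][1]benzofuran-4-ol (both epimers at the sulfonyl carbon)
Conditions: TolSO2Na, HCO2H, CH2Cl2/H2O, 0 °C → rt
Reagents that add atoms: sodium 4-methylbenzenesulfinate, Cc1ccc(S(=O)[O-])cc1.[Na+]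
Why: SN1 substitution of the ortho-hydroxybenzhydrol by sulfinate as in step 13; the acid is weak enough to leave ring D1 closed.

Step 20
Reactants: 27 (2,4-dimethoxyphenyl)methanol; 28 (1R,4R,5R)-4,7,7-trimethyl-6-thiabicyclo[3.2.1]octane (isothiocineole)
Product: 29 (1R,4R,5R,6R)-6-[(2,4-dimethoxyphenyl)methyl]-4,7,7-trimethyl-6-thiabicyclo[3.2.1]octan-6-ium tetrafluoroborate
Conditions: aq. HBF4, CH2Cl2, 0 °C
Reagents that add atoms: tetrafluoroboric acid, [H+].F[B-](F)(F)F
Why: SN1 alkylation of the sulfide by the 2,4-dimethoxybenzyl cation; the bicyclic sulfide is alkylated on its exposed lone pair, so one diastereomer at sulfur is expected.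

Step 21
Reactants: 26 (1R,7R,11bR)-5-[(3,5-dimethoxyphenyl)(4-methylbenzenesulfonyl)methyl]-7-(2,4-dimethoxyphenyl)-8,10-dimethoxy-1-(4-methoxyphenyl)-1,6,7,11b-tetrahydrobenzo[6,7]cyclohepta[1,2,3-cd][1]benzofuran-4-ol; 29 (1R,4R,5R,6R)-6-[(2,4-dimethoxyphenyl)methyl]-4,7,7-trimethyl-6-thiabicyclo[3.2.1]octan-6-ium tetrafluoroborate
Product: 31 nona-O-methyl ether of the target (tetracycle of 22 carrying ring D2 across O4–C4–C5; C-a R; C-b R; C-c R; C-d S; C-e S), via o-quinone methide 30 (not isolated)
Conditions: Cs2CO3, CH2Cl2/MeCN, −20 °C → rt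
Reagents that add atoms: none
Why: Formal (4+1) annulation of a sulfonium ylide with an o-quinone methide as in step 15, now under reagent control: the rigid bicyclic sulfide fixes the conformation and the open face of the ylide, so the ylide carbon (C-e) is formed with one absolute configuration, and the anti betaine with SN2 closure by the phenoxide then fixes C-d trans to it; the distant centres of the substrate are not relied on.

Step 22
Reactants: 31 nona-O-methyl ether of the target
Product: 32 target CNP0283541.1 (C-a R; C-b R; C-c R; C-d S; C-e S)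
Conditions: BBr3, CH2Cl2, −78 → 0 °C; MeOH, aq. NaHCO3
Reagents that add atoms: none
Why: Lewis-acid cleavage of all nine aryl methyl ethers (bromide attacks the methyl group of each aryl ether–boron adduct); the low temperature is meant to keep the benzylic C–O bonds of both dihydrofurans closed, and a transient opening would reclose to the trans rings.

Compound list
1 | methyl 3,5-dimethoxybenzoate | COC(=O)c1cc(OC)cc(OC)c1 | starting material
2 | methyl 2-formyl-3,5-dimethoxybenzoate | COC(=O)c1cc(OC)cc(OC)c1C=O | intermediate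
3 | methyl 2-formyl-3-hydroxy-5-methoxybenzoate | COC(=O)c1cc(OC)cc(O)c1C=O | intermediate
4 | ethyl (2E)-3-[2-hydroxy-4-methoxy-6-(methoxycarbonyl)phenyl]prop-2-enoate | CCOC(=O)/C=C/c1c(O)cc(OC)cc1C(=O)OC | intermediate (not isolated)
5 | methyl 7-methoxy-2-oxo-2H-chromene-5-carboxylate | COC(=O)c1cc(OC)cc2OC(=O)C=Cc12 | intermediate
6 | (2,4-dimethoxyphenyl)boronic acid | COc1ccc(B(O)O)c(OC)c1 | starting material
7 | methyl (4R)-4-(2,4-dimethoxyphenyl)-7-methoxy-2-oxo-3,4-dihydro-2H-chromene-5-carboxylate | COC(=O)c1cc(OC)cc2OC(=O)C[C@H](c3ccc(OC)cc3OC)c12 | intermediate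
8 | methyl (4R)-4-(2,4-dimethoxyphenyl)-2-hydroxy-7-methoxy-3,4-dihydro-2H-chromene-5-carboxylate (both C2 epimers) | COC(=O)c1cc(OC)cc2OC(O)C[C@H](c3ccc(OC)cc3OC)c12 | intermediate
9 | methyl 2-[(1R)-1-(2,4-dimethoxyphenyl)but-3-yn-1-yl]-3-hydroxy-5-methoxybenzoate | COC(=O)c1cc(OC)cc(O)c1[C@@H](c1ccc(OC)cc1OC)CC#C | intermediate
10 | methyl 2-[(1R)-1-(2,4-dimethoxyphenyl)but-3-yn-1-yl]-3,5-dimethoxybenzoate | COC(=O)c1cc(OC)cc(OC)c1[C@@H](c1ccc(OC)cc1OC)CC#C | intermediate
11 | methyl 3-{2-[(1R)-1-(2,4-dimethoxyphenyl)but-3-yn-1-yl]-3,5-dimethoxyphenyl}-3-oxopropanoate | COC(=O)CC(=O)c1cc(OC)cc(OC)c1[C@@H](c1ccc(OC)cc1OC)CC#C | intermediate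
12 | methyl 3-{2-[(1R)-1-(2,4-dimethoxyphenyl)-5-oxohex-3-yn-1-yl]-3,5-dimethoxyphenyl}-3-oxopropanoate | COC(=O)CC(=O)c1cc(OC)cc(OC)c1[C@@H](c1ccc(OC)cc1OC)CC#CC(C)=O | intermediate
13 | methyl (7Z,9R)-9-(2,4-dimethoxyphenyl)-1,3-dimethoxy-5-oxo-7-(2-oxopropylidene)-6,7,8,9-tetrahydro-5H-benzo[7]annulene-6-carboxylate (C6 epimers and enol forms) | COC(=O)C1C(=O)c2cc(OC)cc(OC)c2[C@@H](c2ccc(OC)cc2OC)C/C1=C/C(C)=O | intermediate (not isolated)
14 | (11R)-11-(2,4-dimethoxyphenyl)-6,8-dihydroxy-1,3-dimethoxy-10,11-dihydro-5H-dibenzo[a,d][7]annulen-5-one | Oc1cc(O)c2c(c1)C[C@H](c1ccc(OC)cc1OC)c1c(OC)cc(OC)cc1C2=O | intermediate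
15 | (11R)-11-(2,4-dimethoxyphenyl)-6-hydroxy-1,3-dimethoxy-8-(prop-2-en-1-yloxy)-10,11-dihydro-5H-dibenzo[a,d][7]annulen-5-one | C=CCOc1cc(O)c2c(c1)C[C@H](c1ccc(OC)cc1OC)c1c(OC)cc(OC)cc1C2=O | intermediate
16 | (11R)-11-(2,4-dimethoxyphenyl)-1,3-dimethoxy-8-(prop-2-en-1-yloxy)-10,11-dihydro-5H-dibenzo[a,d][7]annulene-5,6-diol (both C5 epimers) | C=CCOc1cc(O)c2c(c1)C[C@H](c1ccc(OC)cc1OC)c1c(OC)cc(OC)cc1C2O | intermediate
17 | (11R)-11-(2,4-dimethoxyphenyl)-1,3-dimethoxy-5-(4-methylbenzenesulfonyl)-8-(prop-2-en-1-yloxy)-10,11-dihydro-5H-dibenzo[a,d][7]annulen-6-ol (both C5 epimers) | C=CCOc1cc(O)c2c(c1)C[C@H](c1ccc(OC)cc1OC)c1c(OC)cc(OC)cc1C2S(=O)(=O)c1ccc(C)cc1 | intermediate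
18 | (4-methoxyphenyl)methanol | COc1ccc(CO)cc1 | starting material
19 | 1-[(4-methoxyphenyl)methyl]thiolan-1-ium tetrafluoroborate | COc1ccc(C[S+]2CCCC2)cc1.F[B-](F)(F)F | intermediate
20 | (11R)-11-(2,4-dimethoxyphenyl)-1,3-dimethoxy-8-(prop-2-en-1-yloxy)-10,11-dihydro-6H-dibenzo[a,d][7]annulen-6-one (o-quinone methide, C5=C5a) | C=CCOC1=CC(=O)C2=Cc3cc(OC)cc(OC)c3[C@@H](c3ccc(OC)cc3OC)CC2=C1 | intermediate (not isolated)
21 | (1R,7R,11bR)-7-(2,4-dimethoxyphenyl)-8,10-dimethoxy-1-(4-methoxyphenyl)-4-(prop-2-en-1-yloxy)-1,6,7,11b-tetrahydrobenzo[6,7]cyclohepta[1,2,3-cd][1]benzofuran | COc1ccc([C@@H]2Oc3cc(OCC=C)cc4c3[C@H]2c2cc(OC)cc(OC)c2[C@@H](c2ccc(OC)cc2OC)C4)cc1 | intermediate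
22 | (1R,7R,11bR)-7-(2,4-dimethoxyphenyl)-8,10-dimethoxy-1-(4-methoxyphenyl)-1,6,7,11b-tetrahydrobenzo[6,7]cyclohepta[1,2,3-cd][1]benzofuran-4-ol | COc1ccc([C@@H]2Oc3cc(O)cc4c3[C@H]2c2cc(OC)cc(OC)c2[C@@H](c2ccc(OC)cc2OC)C4)cc1 | intermediate
23 | (1R,7R,11bR)-7-(2,4-dimethoxyphenyl)-4-hydroxy-8,10-dimethoxy-1-(4-methoxyphenyl)-1,6,7,11b-tetrahydrobenzo[6,7]cyclohepta[1,2,3-cd][1]benzofuran-5-carbaldehyde | COc1ccc([C@@H]2Oc3cc(O)c(C=O)c4c3[C@H]2c2cc(OC)cc(OC)c2[C@@H](c2ccc(OC)cc2OC)C4)cc1 | intermediate
24 | (3,5-dimethoxyphenyl)magnesium chloride (solution in THF) | COc1cc([Mg]Cl)cc(OC)c1 | starting material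
25 | (1R,7R,11bR)-5-[(3,5-dimethoxyphenyl)(hydroxy)methyl]-7-(2,4-dimethoxyphenyl)-8,10-dimethoxy-1-(4-methoxyphenyl)-1,6,7,11b-tetrahydrobenzo[6,7]cyclohepta[1,2,3-cd][1]benzofuran-4-ol (both carbinol epimers) | COc1ccc([C@@H]2Oc3cc(O)c(C(O)c5cc(OC)cc(OC)c5)c4c3[C@H]2c2cc(OC)cc(OC)c2[C@@H](c2ccc(OC)cc2OC)C4)cc1 | intermediate
26 | (1R,7R,11bR)-5-[(3,5-dimethoxyphenyl)(4-methylbenzenesulfonyl)methyl]-7-(2,4-dimethoxyphenyl)-8,10-dimethoxy-1-(4-methoxyphenyl)-1,6,7,11b-tetrahydrobenzo[6,7]cyclohepta[1,2,3-cd][1]benzofuran-4-ol (both epimers at the sulfonyl carbon) | COc1ccc([C@@H]2Oc3cc(O)c(C(c5cc(OC)cc(OC)c5)S(=O)(=O)c5ccc(C)cc5)c4c3[C@H]2c2cc(OC)cc(OC)c2[C@@H](c2ccc(OC)cc2OC)C4)cc1 | intermediate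
27 | (2,4-dimethoxyphenyl)methanol | COc1ccc(CO)c(OC)c1 | starting material
28 | (1R,4R,5R)-4,7,7-trimethyl-6-thiabicyclo[3.2.1]octane (isothiocineole) | C[C@@H]1CC[C@@H]2C[C@H]1SC2(C)C | starting material
29 | (1R,4R,5R,6R)-6-[(2,4-dimethoxyphenyl)methyl]-4,7,7-trimethyl-6-thiabicyclo[3.2.1]octan-6-ium tetrafluoroborate | C[C@@H]1CC[C@@H]2C[C@H]1[S@@+](Cc1ccc(OC)cc1OC)C2(C)C.F[B-](F)(F)F | intermediate
30 | (1R,7R,11bR)-5-[(3,5-dimethoxyphenyl)methylidene]-7-(2,4-dimethoxyphenyl)-8,10-dimethoxy-1-(4-methoxyphenyl)-1,6,7,11b-tetrahydrobenzo[6,7]cyclohepta[1,2,3-cd][1]benzofuran-4(5H)-one (o-quinone methide) | COc1ccc([C@@H]2OC3=CC(=O)C(=Cc4cc(OC)cc(OC)c4)C4=C3[C@H]2c2cc(OC)cc(OC)c2[C@@H](c2ccc(OC)cc2OC)C4)cc1 | intermediate (not isolated)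
31 | nona-O-methyl ether of the target: tetracycle of 22 with ring D2 fused across O4–C4–C5, C-e bearing 2,4-dimethoxyphenyl on the oxygen side and C-d bearing 3,5-dimethoxyphenyl on C5 (C-a R; C-b R; C-c R; C-d S; C-e S) | COc1ccc([C@@H]2Oc3cc4c(c5c3[C@H]2c2cc(OC)cc(OC)c2[C@@H](c2ccc(OC)cc2OC)C5)[C@H](c2cc(OC)cc(OC)c2)[C@@H](c2ccc(OC)cc2OC)O4)cc1 | intermediate
32 | CNP0283541.1 (C-a R; C-b R; C-c R; C-d S; C-e S) | Oc1ccc([C@@H]2Oc3cc4c(c5c3[C@H]2c2cc(O)cc(O)c2[C@@H](c2ccc(O)cc2O)C5)[C@H](c2cc(O)cc(O)c2)[C@@H](c2ccc(O)cc2O)O4)cc1 | target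

Total step count: 22. Longest linear sequence: 20 steps (steps 1–13, 15–19, 21 and 22, from compound 1); steps 14 and 20 are one-step preparations of the two sulfonium salts.

Least certain steps

Step 10 (key step). The cascade may stall after the conjugate addition or leak into O-acylation, because the ketone enolate needed for the Claisen closure is a minor tautomer of a very stable dienolate. A slow first addition would also give the carbonate time to isomerise the propargylic CH2 and so erode C11. The fallback sets out from 11 and builds ring C at the dione level, with no alkyne.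
- Semi-hydrogenation (H2, Pd/CaCO3–Pb(OAc)2, quinoline) gives methyl 3-{2-[(1R)-1-(2,4-dimethoxyphenyl)but-3-en-1-yl]-3,5-dimethoxyphenyl}-3-oxopropanoate F1.
- Cross-metathesis with methyl vinyl ketone (second-generation Grubbs catalyst, (H2IMes)(PCy3)Cl2Ru=CHPh) gives the (E)-enone methyl 3-{2-[(1R,3E)-1-(2,4-dimethoxyphenyl)-5-oxohex-3-en-1-yl]-3,5-dimethoxyphenyl}-3-oxopropanoate F2.
- NaOMe in MeOH effects the classical Michael–Claisen annulation (7-exo-trig, then 6-exo-trig) to (11R)-11-(2,4-dimethoxyphenyl)-1,3-dimethoxy-5a,7,9,9a,10,11-hexahydro-5H-dibenzo[a,d][7]annulene-5,6,8-trione F3.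
- Dehydrogenation with DDQ returns to the route at 14.

Step 4. Carbometalation may be slow at a coumarin whose C5 ester crowds C4, which would let protodeboronation of the electron-rich boronic acid and hydrolysis of the lactone take over, or would lower the facial selectivity. The fallback sets out from 3.
- Wittig reaction with Ph3P=CHCHO gives methyl 3-hydroxy-5-methoxy-2-[(1E)-3-oxoprop-1-en-1-yl]benzoate F4.
- Amine-catalysed conjugate addition of boronic acid 6 follows, with the diphenylprolinol trimethylsilyl ether enantiomer that leads to the (4R) product. The phenol binds the boronic acid and the aryl group is transferred within the iminium ion.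
- This gives lactol 8 directly, where the route is rejoined.

Step 15. Facial selectivity at C5 may be poor if the C11 aryl group does not sit pseudo-axial in 20, or ring closure of the betaine may be slow in the constrained ring S, so that it reverts while the ylide decays. The fallback sets out from 15 and works under thermodynamic control.
- Addition of (4-methoxybenzyl)magnesium chloride gives (11R)-11-(2,4-dimethoxyphenyl)-1,3-dimethoxy-5-[(4-methoxyphenyl)methyl]-8-(prop-2-en-1-yloxy)-10,11-dihydro-5H-dibenzo[a,d][7]annulene-5,6-diol F5.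
- Catalytic TsOH in toluene dehydrates it to the benzylidene compound (11R)-11-(2,4-dimethoxyphenyl)-1,3-dimethoxy-5-[(4-methoxyphenyl)methylidene]-8-(prop-2-en-1-yloxy)-10,11-dihydro-5H-dibenzo[a,d][7]annulen-6-ol F6.
- Under the same acid the phenol adds across the double bond through the 4-methoxybenzyl cation, returning to the route at 21.

Step 21. Reagent control may be insufficient. The very electron-rich sulfonium salt may ionise so that the ylide adds through a less ordered path, or the facial bias of the substrate may oppose the sulfide, so that the (C-d R, C-e R) diastereomer forms as well. The fallback sets out from 25 and sets C-d by a catalyst.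
- Etherification of the phenol with 2,4-dimethoxybenzyl chloride and K2CO3 gives the 4-O-(2,4-dimethoxybenzyl) ether of 25, F7.
- MnO2 oxidises the carbinol to the 5-(3,5-dimethoxybenzoyl) ketone F8.
- Hydrazine with catalytic AcOH gives its hydrazone F9.
- MnO2 oxidises this to the diaryldiazomethane F10.
- Rh2(PTAD)4 (whichever enantiomer gives the S centre at C-d) effects carbene insertion into the benzylic ether C–H bond to give the cis-fused C-e epimer of 31, F11.
- Catalytic TsOH epimerises C-e through the benzylic cation to the trans ring, returning to the route at 31.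

Step 22. The Lewis acid may ionise the benzylic C–O bonds, above all C-e–O next to the 2,4-dioxygenated ring, with ring opening, epimerisation or Friedel–Crafts recombination, and cleavage of nine ethers may stop short. The fallback sets out from 31 and avoids cations.
- Nucleophilic demethylation with NaSEt in DMF at 140 °C under argon gives the nonaphenoxide.
- The crude product is acetylated (Ac2O, pyridine) to the nonaacetate of the target F12, which can be purified.
- K2CO3 in MeOH removes the acetates, returning to the route at 32.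

Further compounds
F1 | step 10 | methyl 3-{2-[(1R)-1-(2,4-dimethoxyphenyl)but-3-en-1-yl]-3,5-dimethoxyphenyl}-3-oxopropanoate | COC(=O)CC(=O)c1cc(OC)cc(OC)c1[C@@H](c1ccc(OC)cc1OC)CC=C
F2 | step 10 | methyl 3-{2-[(1R,3E)-1-(2,4-dimethoxyphenyl)-5-oxohex-3-en-1-yl]-3,5-dimethoxyphenyl}-3-oxopropanoate | COC(=O)CC(=O)c1cc(OC)cc(OC)c1[C@@H](c1ccc(OC)cc1OC)C/C=C/C(C)=O
F3 | step 10 | (11R)-11-(2,4-dimethoxyphenyl)-1,3-dimethoxy-5a,7,9,9a,10,11-hexahydro-5H-dibenzo[a,d][7]annulene-5,6,8-trione (ring-fusion epimers) | O=C1CC(=O)C2C(C1)C[C@H](c1ccc(OC)cc1OC)c1c(OC)cc(OC)cc1C2=O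
F4 | step 4 | methyl 3-hydroxy-5-methoxy-2-[(1E)-3-oxoprop-1-en-1-yl]benzoate | COC(=O)c1cc(OC)cc(O)c1/C=C/C=O
F5 | step 15 | (11R)-11-(2,4-dimethoxyphenyl)-1,3-dimethoxy-5-[(4-methoxyphenyl)methyl]-8-(prop-2-en-1-yloxy)-10,11-dihydro-5H-dibenzo[a,d][7]annulene-5,6-diol (both C5 epimers) | C=CCOc1cc(O)c2c(c1)C[C@H](c1ccc(OC)cc1OC)c1c(OC)cc(OC)cc1C2(O)Cc1ccc(OC)cc1
F6 | step 15 | (11R)-11-(2,4-dimethoxyphenyl)-1,3-dimethoxy-5-[(4-methoxyphenyl)methylidene]-8-(prop-2-en-1-yloxy)-10,11-dihydro-5H-dibenzo[a,d][7]annulen-6-ol | C=CCOc1cc(O)c2c(c1)C[C@H](c1ccc(OC)cc1OC)c1c(OC)cc(OC)cc1C2=Cc1ccc(OC)cc1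
F7 | step 21 | 4-O-(2,4-dimethoxybenzyl) ether of 25 (both carbinol epimers) | COc1ccc([C@@H]2Oc3cc(OCc6ccc(OC)cc6OC)c(C(O)c5cc(OC)cc(OC)c5)c4c3[C@H]2c2cc(OC)cc(OC)c2[C@@H](c2ccc(OC)cc2OC)C4)cc1
F8 | step 21 | 5-(3,5-dimethoxybenzoyl) ketone from F7 | COc1ccc([C@@H]2Oc3cc(OCc6ccc(OC)cc6OC)c(C(=O)c5cc(OC)cc(OC)c5)c4c3[C@H]2c2cc(OC)cc(OC)c2[C@@H](c2ccc(OC)cc2OC)C4)cc1
F9 | step 21 | hydrazone of F8 | COc1ccc([C@@H]2Oc3cc(OCc6ccc(OC)cc6OC)c(C(=NN)c5cc(OC)cc(OC)c5)c4c3[C@H]2c2cc(OC)cc(OC)c2[C@@H](c2ccc(OC)cc2OC)C4)cc1
F10 | step 21 | diaryldiazomethane from F9 | COc1ccc([C@@H]2Oc3cc(OCc6ccc(OC)cc6OC)c(C(=[N+]=[N-])c5cc(OC)cc(OC)c5)c4c3[C@H]2c2cc(OC)cc(OC)c2[C@@H](c2ccc(OC)cc2OC)C4)cc1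
F11 | step 21 | C-e epimer of 31 with cis ring D2 (C-a R; C-b R; C-c R; C-d S; C-e R) | COc1ccc([C@@H]2Oc3cc4c(c5c3[C@H]2c2cc(OC)cc(OC)c2[C@@H](c2ccc(OC)cc2OC)C5)[C@H](c2cc(OC)cc(OC)c2)[C@H](c2ccc(OC)cc2OC)O4)cc1
F12 | step 22 | nonaacetate of the target | CC(=O)Oc1ccc([C@@H]2Oc3cc4c(c5c3[C@H]2c2cc(OC(C)=O)cc(OC(C)=O)c2[C@@H](c2ccc(OC(C)=O)cc2OC(C)=O)C5)[C@H](c2cc(OC(C)=O)cc(OC(C)=O)c2)[C@@H](c2ccc(OC(C)=O)cc2OC(C)=O)O4)cc1
A1 | alternative 1 | (1R,11bR)-4-(benzyloxy)-7-(2,4-dimethoxyphenyl)-8,10-dimethoxy-1-(4-methoxyphenyl)-1,11b-dihydrobenzo[6,7]cyclohepta[1,2,3-cd][1]benzofuran | COc1ccc([C@@H]2Oc3cc(OCc5ccccc5)cc4c3[C@H]2c2cc(OC)cc(OC)c2C(c2ccc(OC)cc2OC)=C4)cc1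
A2 | alternative 1 | (2R,3R)-6-(benzyloxy)-3-[2-(2,4-dimethoxybenzoyl)-3,5-dimethoxyphenyl]-2-(4-methoxyphenyl)-2,3-dihydro-1-benzofuran-4-carbaldehyde | COc1ccc([C@@H]2Oc3cc(OCc4ccccc4)cc(C=O)c3[C@H]2c2cc(OC)cc(OC)c2C(=O)c2ccc(OC)cc2OC)cc1
A3 | alternative 2 | (2S,3S)-4-bromo-2-(2,4-dimethoxyphenyl)-3-(3,5-dimethoxyphenyl)-6-methoxy-2,3-dihydro-1-benzofuran | COc1cc2c(c(Br)c1)[C@H](c1cc(OC)cc(OC)c1)[C@@H](c1ccc(OC)cc1OC)O2
A4 | alternative 2 | 2-bromo-6-[(tert-butoxycarbonyl)oxy]-4-methoxybenzaldehyde | COc1cc(Br)c(C=O)c(OC(=O)OC(C)(C)C)c1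
A5 | alternative 3 | target skeleton with ring B as 10-ethoxy-8-hydroxy and all other phenols methylated | COc1ccc([C@@H]2Oc3cc4c(c5c3[C@H]2c2cc(OCC)cc(O)c2[C@@H](c2ccc(OC)cc2OC)C5)[C@H](c2cc(OC)cc(OC)c2)[C@@H](c2ccc(OC)cc2OC)O4)cc1
A6 | alternative 3 | diazomethyl ketone on the cycloheptene that holds ring C, both dihydrofurans and C-c | COc1ccc([C@@H]2Oc3cc4c(c5c3[C@H]2C(C(=O)C=[N+]=[N-])=C[C@@H](c2ccc(OC)cc2OC)C5)[C@H](c2cc(OC)cc(OC)c2)[C@@H](c2ccc(OC)cc2OC)O4)cc1
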